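**Strategy.** The route rests on cutting pyran ring C of the upper unit (O1, C2, C3, C4, C4a, C8a) at O1–C2 and C3–C4. Ring A with C4, which already bears C8′ of the lower epicatechin, is treated as a latent ortho-quinone methide, and C2–C3 with catechol ring B as a Z-alkene whose silicon stands in for the C3 oxygen. One acid-catalysed hetero-Diels–Alder reaction of a (Z)-styrylsilane then closes ring C, makes both bonds and sets C2, C3 and C4. Its precursor is an ortho-hydroxybenzhydrol joining a 2-hydroxy-4,6-dibenzyloxyphenyl ring to C8 of O-benzylated, O3-silylated epicatechin, assembled by adding the 8-lithio flavan to a ring A salicylaldehyde.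

Key step: step 11

**Remarks on the chemistry (assumptions)**
- The target is read as epicatechin-(4β→8)-epicatechin 3,3′-bis-O-gallate: upper unit 2R,3R,4R (2,3-cis-3,4-trans), lower unit 2R,3R.
- TBS = tert-butyldimethylsilyl. Compounds 5, 11 and 21 and the reagents named are taken as purchasable.
- The sense of induction of the chiral phosphoric acid in step 11 cannot be predicted with confidence. Whichever antipode proves to be the matched one would be used.
- The carbinol carbon of 9 and 10 is formed as both epimers. This has no consequence because it becomes the trigonal methide carbon.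
- Precursor design: the lower unit is the nucleophile and ring A the aldehyde, so no regiochemical question arises on ring A. The ring A phenol is masked as an allyl ether so that it is freed without acid next to the acid-labile benzhydrol.

**Step 1**
Reactants: 1 (−)-epicatechin
Product: 2 5,7,3′,4′-tetra-O-benzylepicatechin
Conditions: BnBr (4.4 equiv), K2CO3, DMF, 0 °C to rt, argon
Reagents that add atoms: benzyl bromide BrCc1ccccc1
Why: Williamson etherification with a carbonate base alkylates the four phenols and leaves the far less acidic secondary C3 alcohol free; neither stereocenter takes part.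

**Step 2**
Reactants: 2 5,7,3′,4′-tetra-O-benzylepicatechin
Product: 3 5,7,3′,4′-tetra-O-benzyl-3-O-TBS-epicatechin
Conditions: TBSCl, imidazole, DMF, rt
Reagents that add atoms: tert-butyldimethylsilyl chloride CC(C)(C)[Si](C)(C)Cl
Why: Imidazole-promoted silylation of the secondary alcohol removes the only acidic proton before the lithiation and gives a group that should survive the weak acid of step 11.

**Step 3**
Reactants: 3 5,7,3′,4′-tetra-O-benzyl-3-O-TBS-epicatechin
Product: 4 8-bromo-5,7,3′,4′-tetra-O-benzyl-3-O-TBS-epicatechin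
Conditions: NBS (1.0 equiv), CH2Cl2, −78 °C to 0 °C
Reagents that add atoms: N-bromosuccinimide O=C1CCC(=O)N1Br
Why: Electrophilic aromatic bromination goes to C8, the most nucleophilic position of the 5,7-dialkoxychroman ring (C6 lies between two benzyloxy groups), and one equivalent at low temperature should avoid the 6,8-dibromide.

**Step 4**
Reactants: 5 2,4,6-trihydroxybenzaldehyde
Product: 6 4,6-bis(benzyloxy)-2-hydroxybenzaldehyde
Conditions: BnBr (2.05 equiv), K2CO3 (2.2 equiv), DMF, 0 °C to rt
Reagents that add atoms: benzyl bromide BrCc1ccccc1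
Why: Williamson etherification should stop at the bis-ether because the last ortho phenol is held in a hydrogen bond to the formyl oxygen and is the least reactive.

**Step 5**
Reactants: 6 4,6-bis(benzyloxy)-2-hydroxybenzaldehyde
Product: 7 2-(allyloxy)-4,6-bis(benzyloxy)benzaldehyde
Conditions: allyl bromide (1.5 equiv), K2CO3, DMF, 50 °C
Reagents that add atoms: allyl bromide C=CCBr
Why: Williamson etherification with gentle heating alkylates the chelated phenol; allyl is chosen because zerovalent palladium removes it later under non-acidic conditions.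

**Step 6**
Reactants: 4 8-bromo-5,7,3′,4′-tetra-O-benzyl-3-O-TBS-epicatechin; 7 2-(allyloxy)-4,6-bis(benzyloxy)benzaldehyde
Product: 9 [2-(allyloxy)-4,6-bis(benzyloxy)phenyl](5,7,3′,4′-tetra-O-benzyl-3-O-TBS-epicatechin-8-yl)methanol (both carbinol epimers), via 8-lithioflavan 8 (not isolated)
Conditions: 4, t-BuLi (2.0 equiv), THF, −78 °C; then 7 (1.2 equiv), −78 °C to −40 °C; then H2O
Reagents that add atoms: none
Why: Bromine–lithium exchange outruns any deprotonation at −78 °C and the aryllithium adds 1,2 to the aldehyde (organolithium carbonyl addition); the new carbinol center is not controlled and need not be.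

**Step 7**
Reactants: 9 [2-(allyloxy)-4,6-bis(benzyloxy)phenyl](5,7,3′,4′-tetra-O-benzyl-3-O-TBS-epicatechin-8-yl)methanol
Product: 10 [4,6-bis(benzyloxy)-2-hydroxyphenyl](5,7,3′,4′-tetra-O-benzyl-3-O-TBS-epicatechin-8-yl)methanol (both carbinol epimers)
Conditions: Pd(PPh3)4 (5 mol %), morpholine (5 equiv), THF, rt; filtration through Et3N-deactivated silica
Reagents that add atoms: none
Why: In this Tsuji–Trost deallylation zerovalent palladium ionises the aryl allyl ether and morpholine traps the allyl unit, and the basic medium leaves the benzhydrol, the benzyl ethers and the silyl ether untouched.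

**Step 8**
Reactants: 11 3,4-bis(benzyloxy)benzaldehyde
Product: 12 1,2-bis(benzyloxy)-4-ethynylbenzene
Conditions: dimethyl (1-diazo-2-oxopropyl)phosphonate (1.3 equiv), K2CO3, MeOH, rt
Reagents that add atoms: dimethyl (1-diazo-2-oxopropyl)phosphonate COP(=O)(OC)C(=[N+]=[N-])C(C)=O
Why: Ohira–Bestmann homologation: methanolysis releases the diazomethylphosphonate anion, which olefinates the aldehyde, and loss of N2 with 1,2-hydrogen shift gives the terminal alkyne under conditions that benzyl ethers tolerate.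

**Step 9**
Reactants: 12 1,2-bis(benzyloxy)-4-ethynylbenzene
Product: 14 benzyl{[3,4-bis(benzyloxy)phenyl]ethynyl}dimethylsilane, via lithium acetylide 13 (not isolated)
Conditions: n-BuLi (1.05 equiv), THF, −78 °C; then BnMe2SiCl, −78 °C to rt
Reagents that add atoms: benzylchlorodimethylsilane C[Si](C)(Cl)Cc1ccccc1
Why: Deprotonation of the alkyne and silylation of the acetylide at carbon; the benzyldimethylsilyl group is chosen because fluoride and peroxide unmask it later, not electrophiles that the electron-rich rings would not survive.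

**Step 10**
Reactants: 14 benzyl{[3,4-bis(benzyloxy)phenyl]ethynyl}dimethylsilane
Product: 16 (Z)-benzyl{2-[3,4-bis(benzyloxy)phenyl]ethenyl}dimethylsilane, via alkenylalane 15 (not isolated)
Conditions: i-Bu2AlH (1.1 equiv), N-methylpyrrolidine (1.1 equiv), heptane–toluene, 60 °C; then H2O, 0 °C
Reagents that add atoms: none
Why: Hydroalumination of a 1-silylalkyne in the presence of a tertiary amine donor is a syn addition whose α-silyl alkenylalane does not isomerise, and protonolysis with retention should give the Z-alkene.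

**Step 11**
Reactants: 10 [4,6-bis(benzyloxy)-2-hydroxyphenyl](5,7,3′,4′-tetra-O-benzyl-3-O-TBS-epicatechin-8-yl)methanol; 16 (Z)-benzyl{2-[3,4-bis(benzyloxy)phenyl]ethenyl}dimethylsilane
Product: 18 3α-(benzyldimethylsilyl)-5,7,3′,4′-tetra-O-benzylflavan-(4β→8)-(5,7,3′,4′-tetra-O-benzyl-3-O-TBS-epicatechin) with the upper unit 2R,3R,4R (2,3-cis-3,4-trans), via ortho-quinone methide 17 (not isolated)
Conditions: 3,3′-bis(2,4,6-triisopropylphenyl)-1,1′-binaphthyl-2,2′-diyl hydrogen phosphate (10 mol %, antipode chosen for the 2R,3R,4R upper unit), 16 (3 equiv), 5 Å molecular sieves, toluene, −20 °C, slow addition of 10; Et3N quench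
Reagents that add atoms: none
Why: Proposed new method: the phosphoric acid ionises the doubly activated benzhydrol and the ring A phenol, hydrogen-bonded to the phosphate, collapses to ortho-quinone methide 17, a 1-oxadiene (O1=C8a–C4a=C4) that is attacked at C4 by the silicon-bearing alkene carbon while the phenolic oxygen bonds to the benzylic carbon, whose developing positive charge is stabilised by the para-benzyloxy group of ring B and by the antiperiplanar C–Si bond, in one asynchronous suprafacial [4+2] event. The closest known reaction type is the Brønsted-acid-catalysed inverse-demand hetero-Diels–Alder reaction of ortho-quinone methides, released from ortho-hydroxybenzhydrols, with electron-rich styrenes to give 2,4-diarylchromans; a β-silylstyrene has not been shown as the two-carbon partner. Ring C is closed by intermolecular [4+2] cycloaddition, with O1–C2 and C3–C4 formed on the same face of the alkene. C2 and C3 are set relative to each other by the Z geometry of 16, retained because ring closure should outrun rotation about C2–C3, so that silicon and ring B end up cis; C4 is set relative to C3 by endo approach of the alkene to the methide whose lower-unit aryl is turned to the carbonyl side by the C5 benzyloxy group, which places that aryl anti to silicon (3,4-trans, 2,4-trans); the absolute sense is set by the chiral phosphate bound at O1 acting with the twisted homochiral lower-unit aryl, and a minor diastereomer would be removed by chromatography. The step needs facial and endo selectivity and also ring closure in preference to loss of silicon and to Friedel–Crafts attack of C6′–H on the methide; it relies on the phenoxide oxygen held next to the cationic center, on the O3′ silyl ether leaving no free hydroxyl, and on slow addition of 10 to an excess of 16.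

**Step 12**
Reactants: 18 3α-(benzyldimethylsilyl)-5,7,3′,4′-tetra-O-benzylflavan-(4β→8)-(5,7,3′,4′-tetra-O-benzyl-3-O-TBS-epicatechin)
Product: 20 5,7,3′,4′-tetra-O-benzylepicatechin-(4β→8)-5,7,3′,4′-tetra-O-benzylepicatechin (octa-O-benzylprocyanidin B2), via silanol 19 (not isolated)
Conditions: Bu4NF (6 equiv), THF, 0 °C to rt; then KHCO3, 30% H2O2, MeOH, rt to 40 °C; aq. Na2S2O3
Reagents that add atoms: hydrogen peroxide OO
Why: Tamao–Fleming oxidation: fluoride cleaves the benzyl–silicon bond and the O3′ silyl ether, and in the peroxide adduct of the silanol C3 migrates from silicon to oxygen with retention, so the 3α configuration set in step 11 passes unchanged into the alcohol.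

**Step 13**
Reactants: 20 octa-O-benzylprocyanidin B2; 21 3,4,5-tris(benzyloxy)benzoic acid (6 equiv)
Product: 22 octa-O-benzylprocyanidin B2 3,3′-bis[3,4,5-tris(benzyloxy)benzoate]
Conditions: DCC (6 equiv), DMAP (2 equiv), CH2Cl2, rt
Reagents that add atoms: none
Why: Steglich esterification through the acylpyridinium ion acylates both secondary axial alcohols without touching a stereocenter, the reagents being used in excess because the upper O3 is flanked by two aryl-bearing carbons.

**Step 14**
Reactants: 22 octa-O-benzylprocyanidin B2 3,3′-bis[3,4,5-tris(benzyloxy)benzoate]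
Product: 23 3,3′-digalloylprocyanidin B2
Conditions: H2 (1 atm), Pd(OH)2/C, THF/MeOH/H2O, rt; filtration, lyophilisation
Reagents that add atoms: none
Why: Hydrogenolysis of the fourteen benzyl ethers under neutral conditions should leave the gallate esters, the C4–C8′ bond and all five stereocenters untouched.

**Compound list**

1 | (−)-epicatechin (2R,3R) | O[C@@H]1Cc2c(O)cc(O)cc2O[C@@H]1c1ccc(O)c(O)c1 | starting material
2 | 5,7,3′,4′-tetra-O-benzylepicatechin | O[C@@H]1Cc2c(OCc3ccccc3)cc(OCc3ccccc3)cc2O[C@@H]1c1ccc(OCc2ccccc2)c(OCc2ccccc2)c1 | intermediate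
3 | 5,7,3′,4′-tetra-O-benzyl-3-O-TBS-epicatechin | CC(C)(C)[Si](C)(C)O[C@@H]1Cc2c(OCc3ccccc3)cc(OCc3ccccc3)cc2O[C@@H]1c1ccc(OCc2ccccc2)c(OCc2ccccc2)c1 | intermediate
4 | 8-bromo-5,7,3′,4′-tetra-O-benzyl-3-O-TBS-epicatechin | CC(C)(C)[Si](C)(C)O[C@@H]1Cc2c(OCc3ccccc3)cc(OCc3ccccc3)c(Br)c2O[C@@H]1c1ccc(OCc2ccccc2)c(OCc2ccccc2)c1 | intermediate
5 | 2,4,6-trihydroxybenzaldehyde | O=Cc1c(O)cc(O)cc1O | starting material
6 | 4,6-bis(benzyloxy)-2-hydroxybenzaldehyde | O=Cc1c(O)cc(OCc2ccccc2)cc1OCc1ccccc1 | intermediate
7 | 2-(allyloxy)-4,6-bis(benzyloxy)benzaldehyde | C=CCOc1cc(OCc2ccccc2)cc(OCc2ccccc2)c1C=O | intermediate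
8 | 8-lithio-5,7,3′,4′-tetra-O-benzyl-3-O-TBS-epicatechin | CC(C)(C)[Si](C)(C)O[C@@H]1Cc2c(OCc3ccccc3)cc(OCc3ccccc3)c([Li])c2O[C@@H]1c1ccc(OCc2ccccc2)c(OCc2ccccc2)c1 | intermediate
9 | [2-(allyloxy)-4,6-bis(benzyloxy)phenyl](5,7,3′,4′-tetra-O-benzyl-3-O-TBS-epicatechin-8-yl)methanol, carbinol epimers | C=CCOc1cc(OCc2ccccc2)cc(OCc2ccccc2)c1C(O)c1c(OCc2ccccc2)cc(OCc2ccccc2)c2c1O[C@H](c1ccc(OCc3ccccc3)c(OCc3ccccc3)c1)[C@H](O[Si](C)(C)C(C)(C)C)C2 | intermediate
10 | [4,6-bis(benzyloxy)-2-hydroxyphenyl](5,7,3′,4′-tetra-O-benzyl-3-O-TBS-epicatechin-8-yl)methanol, carbinol epimers (precursor of the key step) | Oc1cc(OCc2ccccc2)cc(OCc2ccccc2)c1C(O)c1c(OCc2ccccc2)cc(OCc2ccccc2)c2c1O[C@H](c1ccc(OCc3ccccc3)c(OCc3ccccc3)c1)[C@H](O[Si](C)(C)C(C)(C)C)C2 | intermediate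
11 | 3,4-bis(benzyloxy)benzaldehyde | O=Cc1ccc(OCc2ccccc2)c(OCc2ccccc2)c1 | starting material
12 | 1,2-bis(benzyloxy)-4-ethynylbenzene | C#Cc1ccc(OCc2ccccc2)c(OCc2ccccc2)c1 | intermediate
13 | lithium [3,4-bis(benzyloxy)phenyl]acetylide | [Li]C#Cc1ccc(OCc2ccccc2)c(OCc2ccccc2)c1 | intermediate
14 | benzyl{[3,4-bis(benzyloxy)phenyl]ethynyl}dimethylsilane | C[Si](C)(Cc1ccccc1)C#Cc1ccc(OCc2ccccc2)c(OCc2ccccc2)c1 | intermediate
15 | (Z)-{1-(benzyldimethylsilyl)-2-[3,4-bis(benzyloxy)phenyl]ethenyl}diisobutylalane (Al cis to H, Si cis to aryl) | CC(C)C[Al](CC(C)C)/C(=C/c1ccc(OCc2ccccc2)c(OCc2ccccc2)c1)[Si](C)(C)Cc1ccccc1 | intermediate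
16 | (Z)-benzyl{2-[3,4-bis(benzyloxy)phenyl]ethenyl}dimethylsilane | C[Si](C)(Cc1ccccc1)/C=C\c1ccc(OCc2ccccc2)c(OCc2ccccc2)c1 | intermediate
17 | (Z)-3,5-bis(benzyloxy)-6-[(5,7,3′,4′-tetra-O-benzyl-3-O-TBS-epicatechin-8-yl)methylidene]cyclohexa-2,4-dien-1-one (ortho-quinone methide, aryl syn to C=O) | O=C1C=C(OCc2ccccc2)C=C(OCc2ccccc2)/C1=C/c1c(OCc2ccccc2)cc(OCc2ccccc2)c2c1O[C@H](c1ccc(OCc3ccccc3)c(OCc3ccccc3)c1)[C@H](O[Si](C)(C)C(C)(C)C)C2 | intermediate
18 | 3α-(benzyldimethylsilyl)-5,7,3′,4′-tetra-O-benzylflavan-(4β→8)-(5,7,3′,4′-tetra-O-benzyl-3-O-TBS-epicatechin), upper unit 2R,3R,4R (product of the key step) | C[Si](C)(Cc1ccccc1)[C@@H]1[C@@H](c2c(OCc3ccccc3)cc(OCc3ccccc3)c3c2O[C@H](c2ccc(OCc4ccccc4)c(OCc4ccccc4)c2)[C@H](O[Si](C)(C)C(C)(C)C)C3)c2c(OCc3ccccc3)cc(OCc3ccccc3)cc2O[C@@H]1c1ccc(OCc2ccccc2)c(OCc2ccccc2)c1 | intermediate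
19 | 3α-(hydroxydimethylsilyl)-5,7,3′,4′-tetra-O-benzylflavan-(4β→8)-5,7,3′,4′-tetra-O-benzylepicatechin | C[Si](C)(O)[C@@H]1[C@@H](c2c(OCc3ccccc3)cc(OCc3ccccc3)c3c2O[C@H](c2ccc(OCc4ccccc4)c(OCc4ccccc4)c2)[C@H](O)C3)c2c(OCc3ccccc3)cc(OCc3ccccc3)cc2O[C@@H]1c1ccc(OCc2ccccc2)c(OCc2ccccc2)c1 | intermediate
20 | 5,7,3′,4′-tetra-O-benzylepicatechin-(4β→8)-5,7,3′,4′-tetra-O-benzylepicatechin (octa-O-benzylprocyanidin B2) | O[C@@H]1[C@@H](c2c(OCc3ccccc3)cc(OCc3ccccc3)c3c2O[C@H](c2ccc(OCc4ccccc4)c(OCc4ccccc4)c2)[C@H](O)C3)c2c(OCc3ccccc3)cc(OCc3ccccc3)cc2O[C@@H]1c1ccc(OCc2ccccc2)c(OCc2ccccc2)c1 | intermediate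
21 | 3,4,5-tris(benzyloxy)benzoic acid | OC(=O)c1cc(OCc2ccccc2)c(OCc2ccccc2)c(OCc2ccccc2)c1 | starting material
22 | octa-O-benzylprocyanidin B2 3,3′-bis[3,4,5-tris(benzyloxy)benzoate] | O=C(O[C@@H]1[C@@H](c2c(OCc3ccccc3)cc(OCc3ccccc3)c3c2O[C@H](c2ccc(OCc4ccccc4)c(OCc4ccccc4)c2)[C@H](OC(=O)c2cc(OCc4ccccc4)c(OCc4ccccc4)c(OCc4ccccc4)c2)C3)c2c(OCc3ccccc3)cc(OCc3ccccc3)cc2O[C@@H]1c1ccc(OCc2ccccc2)c(OCc2ccccc2)c1)c1cc(OCc2ccccc2)c(OCc2ccccc2)c(OCc2ccccc2)c1 | intermediate
23 | 3,3′-digalloylprocyanidin B2 | O=C(O[C@@H]1[C@@H](c2c(O)cc(O)c3c2O[C@H](c2ccc(O)c(O)c2)[C@H](OC(=O)c2cc(O)c(O)c(O)c2)C3)c2c(O)cc(O)cc2O[C@@H]1c1ccc(O)c(O)c1)c1cc(O)c(O)c(O)c1 | target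

**Total step count:** 14
**Longest linear sequence:** 9 steps (1, 2, 3, 6, 7, 11, 12, 13, 14)

**Steps most likely to fail**

Step 11. The β-silyl benzylic cation may lose silicon instead of closing ring C. The methide may be consumed by Friedel–Crafts self-condensation. Rotation about C2–C3 may erode the cis relation, or the acid may discriminate the two faces poorly. The fallback takes the upper unit from the chiral pool by known chemistry and sets out from compound 2. Oxidation at C4 with DDQ in CH2Cl2 in the presence of ethylene glycol would give 4β-(2-hydroxyethoxy)-5,7,3′,4′-tetra-O-benzylepicatechin F1. TiCl4 in CH2Cl2/THF at 0 °C would then ionise F1 in the presence of an excess of 2, whose C8 attacks the C4 cation anti to the C3 oxygen. This gives diol 20 directly, where the route is rejoined before step 13.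

Step 12. During the long exposure to fluoride needed to cleave the hindered O3′ silyl ether, the pentacoordinate silicon at C3 may expel the O1 aryloxide and open ring C, or the oxidation at the hindered axial C3 may stall. The fallback separates the two events and sets out from 18. Brief treatment with Bu4NF (1.5 equiv, 0 °C) followed at once by KHCO3/H2O2 would give 5,7,3′,4′-tetra-O-benzylepicatechin-(4β→8)-5,7,3′,4′-tetra-O-benzyl-3-O-TBS-epicatechin F2, which no longer carries silicon on carbon. The silyl ether would then be cleaved with HF·pyridine in THF to give 20, where the route is rejoined.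

Step 7. The very electron-rich benzhydrol may ionise and self-condense during the palladium-mediated unmasking and the purification that follows. The fallback uses no protecting group and sets out from 6 and 4. NaH in THF would convert 6 into sodium 3,5-bis(benzyloxy)-2-formylphenolate F3. Aryllithium 8, made from 4 as in step 6, would be added to it at −78 °C and the mixture warmed to 0 °C. Work-up with aqueous NaHCO3 would give 10, which would be dried and taken at once into step 11, where the route is rejoined.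

**Further compounds**

F1 | step 11 | 4β-(2-hydroxyethoxy)-5,7,3′,4′-tetra-O-benzylepicatechin | O[C@@H]1[C@@H](OCCO)c2c(OCc3ccccc3)cc(OCc3ccccc3)cc2O[C@@H]1c1ccc(OCc2ccccc2)c(OCc2ccccc2)c1
F2 | step 12 | 5,7,3′,4′-tetra-O-benzylepicatechin-(4β→8)-5,7,3′,4′-tetra-O-benzyl-3-O-TBS-epicatechin | O[C@@H]1[C@@H](c2c(OCc3ccccc3)cc(OCc3ccccc3)c3c2O[C@H](c2ccc(OCc4ccccc4)c(OCc4ccccc4)c2)[C@H](O[Si](C)(C)C(C)(C)C)C3)c2c(OCc3ccccc3)cc(OCc3ccccc3)cc2O[C@@H]1c1ccc(OCc2ccccc2)c(OCc2ccccc2)c1
F3 | step 7 | sodium 3,5-bis(benzyloxy)-2-formylphenolate | [Na+].[O-]c1cc(OCc2ccccc2)cc(OCc2ccccc2)c1C=O
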